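**Plan**

- Retrosynthesis: the enol-lactone bond O2–C3 is cut first, giving a 2-alkynylbenzoic acid. The freed C1 carboxyl is then tied to O2' of the phenoxy ring as a seven-membered depsidone lactone. In that lactone the hindered diaryl ether bond O–C1' is cut as a C–H/O–H pair, leaving a simple depside. The last cuts are the ester C1–O2' and the aryl–alkyne bond.
- Forward: Sonogashira coupling on a benzodioxinone triflate, ester union with olivetol monomethyl ether, anodic closure of the dioxepinone ring (this makes the diaryl ether), hydroxide opening, and finally 6-endo closure of the pyranone ring.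
- Enabling feature: the lactone carbonyl C1 is ortho to the ether carbon C8 on the isocoumarin ring, and the free 2'-OH is ortho to the ether carbon C1' on the phenoxy ring. A C1–O2' ester therefore holds the C8 oxygen within a seven-membered ring of C1'. C1' is also para to the 4'-OMe group, the site of highest charge in the radical cation of that ring.
- Stereochemistry: the target has no stereocentre, so none is set.

Key step: step 6

Remark: the SMILES contains no stereocentre and the diaryl ether axis is taken as freely rotating, so the compound is achiral and the "single enantiomer" clause needs no enantiocontrol.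

**Route**

Step 1
Reactants: 1 olivetol (5-pentylbenzene-1,3-diol)
Product: 2 3-methoxy-5-pentylphenol
Conditions: MeI (1.0 equiv), K2CO3 (1.0 equiv), acetone, reflux; chromatography to remove unreacted 1 and the dimethyl ether
Reagents that add atoms: iodomethane, CI
Why: Williamson mono-O-methylation of a symmetric resorcinol, in which the two hydroxyls are equivalent so only one mono-ether can form and limiting MeI should keep the dimethyl ether down (statistical, diol recoverable).

Step 2
Reactants: 3 5,7-dihydroxy-2,2-dimethyl-4H-1,3-benzodioxin-4-one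
Product: 4 5-hydroxy-2,2-dimethyl-4-oxo-4H-1,3-benzodioxin-7-yl 4-methylbenzenesulfonate
Conditions: TsCl (1.05 equiv), Et3N (1.2 equiv), CH2Cl2, 0 °C to rt
Reagents that add atoms: 4-toluenesulfonyl chloride, Cc1ccc(cc1)S(Cl)(=O)=O
Why: selective O-sulfonylation of the free, more acidic 7-OH (para to the carbonyl), while the 5-OH is chelated to C4=O and should stay untouched.

Step 3
Reactants: 4 5-hydroxy-2,2-dimethyl-4-oxo-4H-1,3-benzodioxin-7-yl 4-methylbenzenesulfonate
Product: 5 2,2-dimethyl-4-oxo-5-{[(trifluoromethyl)sulfonyl]oxy}-4H-1,3-benzodioxin-7-yl 4-methylbenzenesulfonate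
Conditions: Tf2O (1.2 equiv), pyridine, CH2Cl2, 0 °C
Reagents that add atoms: trifluoromethanesulfonic anhydride, O=S(=O)(OS(=O)(=O)C(F)(F)F)C(F)(F)F
Why: O-triflation of the remaining chelated phenol, a standard activation of 5-hydroxybenzodioxinones for cross-coupling.

Step 4
Reactants: 5 2,2-dimethyl-4-oxo-5-{[(trifluoromethyl)sulfonyl]oxy}-4H-1,3-benzodioxin-7-yl 4-methylbenzenesulfonate; 6 1-heptyne
Product: 7 5-(hept-1-yn-1-yl)-2,2-dimethyl-4-oxo-4H-1,3-benzodioxin-7-yl 4-methylbenzenesulfonate
Conditions: PdCl2(PPh3)2 (5 mol %), CuI (10 mol %), Et3N (3 equiv), DMF, 60 °C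
Reagents that add atoms: none
Why: Sonogashira coupling, in which oxidative addition should occur only at the aryl triflate activated by the ortho carbonyl, the aryl tosylate being inert to Pd/PPh3.

Step 5
Reactants: 7 5-(hept-1-yn-1-yl)-2,2-dimethyl-4-oxo-4H-1,3-benzodioxin-7-yl 4-methylbenzenesulfonate; 2 3-methoxy-5-pentylphenol
Product: 8 3-methoxy-5-pentylphenyl 2-(hept-1-yn-1-yl)-6-hydroxy-4-(tosyloxy)benzoate
Conditions: 2 (1.2 equiv), NaH (1.2 equiv), THF/DMF 4:1, 0 to 45 °C; then 1 M HCl
Reagents that add atoms: none
Why: transesterification by nucleophilic opening of the benzodioxinone, in which the phenoxide adds to C4=O and the ring-opened hemiketal alkoxide loses acetone to give the chelated salicylate phenoxide, which should make the acyl transfer irreversible.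

Step 6
Reactants: 8 3-methoxy-5-pentylphenyl 2-(hept-1-yn-1-yl)-6-hydroxy-4-(tosyloxy)benzoate
Product: 9 1-(hept-1-yn-1-yl)-8-methoxy-11-oxo-6-pentyl-11H-dibenzo[b,e][1,4]dioxepin-3-yl 4-methylbenzenesulfonate
Conditions: undivided cell, boron-doped diamond anode, Pt cathode, constant current 3 mA cm-2 to 2.2 F mol-1, n-Bu4NPF6 (0.1 M), HFIP, 5 mM substrate, 25 °C
Reagents that add atoms: none
Why: Proposed new method: anodic one-electron oxidation should occur at the methoxy-pentyl ring, the only electron-rich arene of 8 (the other ring carries the ester, the sulfonate and the alkyne), giving an anisole-type radical cation with its positive charge largest para to the methoxy group, at C1'; the salicylate OH, freed from its hydrogen bond by HFIP and held by the ester two atoms from C2', adds to C1', and loss of a second electron and a proton rearomatizes the ring while HFIP is reduced to H2 at the cathode. The closest known reaction types are anodic dehydrogenative C–H/O–H and C–H/N–H cyclizations of arene radical cations in HFIP (lactonization of biaryl acids, benzoxazole formation), hypervalent-iodine substitution of alkoxyarenes through radical cations, and the biosynthetic oxidative closure of depsides to depsidones. The dioxepinone closes as a seven-membered ring by attack of oxygen on the arene carbon ortho to the tethering ester oxygen (formally 7-endo with respect to the C1'=C2' bond, with the ester in its s-cis lactone geometry). No stereocentre is formed. The step needs selectivity for C1' over C3' (the only other carbon the tether can reach, C5' being out of reach) and for cyclization over intermolecular biaryl coupling; the first should follow from the para-to-OMe charge distribution and the second from high dilution. The benzylic C–H of the pentyl group is meta to the methoxy group and poorly activated, and the product radical cation has no free para position and no tethered nucleophile, so it should be returned to neutral product at the cathode.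

Step 7
Reactants: 9 1-(hept-1-yn-1-yl)-8-methoxy-11-oxo-6-pentyl-11H-dibenzo[b,e][1,4]dioxepin-3-yl 4-methylbenzenesulfonate
Product: 11 2-(hept-1-yn-1-yl)-4-hydroxy-6-(2-hydroxy-4-methoxy-6-pentylphenoxy)benzoic acid, via ring-opened tosyl acid 10 (not isolated)
Conditions: KOH (8 equiv), 1,4-dioxane/H2O 3:1, degassed, 80 °C; then 1 M HCl, 0 °C
Reagents that add atoms: potassium hydroxide, [K+].[OH-]
Why: saponification, in which hydroxide opens the strained seven-membered aryl-ester lactone at the acyl carbon and then cleaves the aryl sulfonate at sulfur, so one operation should unveil the acid and both phenols while the diaryl ether, methyl ether and alkyne are inert.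

Step 8
Reactants: 11 2-(hept-1-yn-1-yl)-4-hydroxy-6-(2-hydroxy-4-methoxy-6-pentylphenoxy)benzoic acid
Product: 12 6-hydroxy-8-(2-hydroxy-4-methoxy-6-pentylphenoxy)-3-pentyl-1H-isochromen-1-one (Compound NP-007099)
Conditions: TfOH (10 mol %), 1,2-dichloroethane, 50 °C
Reagents that add atoms: none
Why: Brønsted acid-catalysed 6-endo-dig cycloisomerization of a 2-alkynylbenzoic acid, in which positive charge should build at the pentyl-bearing alkyne carbon (the ring-bound carbon is deactivated by the ortho carboxyl and both ring oxygens are meta to it) and the carboxyl oxygen closes the enol lactone, the thermodynamically preferred isomer.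

**Compound list**

1 | olivetol (5-pentylbenzene-1,3-diol) | CCCCCc1cc(O)cc(O)c1 | starting material
2 | 3-methoxy-5-pentylphenol | CCCCCc1cc(O)cc(OC)c1 | intermediate
3 | 5,7-dihydroxy-2,2-dimethyl-4H-1,3-benzodioxin-4-one | CC1(C)Oc2cc(O)cc(O)c2C(=O)O1 | starting material
4 | 5-hydroxy-2,2-dimethyl-4-oxo-4H-1,3-benzodioxin-7-yl 4-methylbenzenesulfonate | CC1(C)Oc2cc(OS(=O)(=O)c3ccc(C)cc3)cc(O)c2C(=O)O1 | intermediate
5 | 2,2-dimethyl-4-oxo-5-{[(trifluoromethyl)sulfonyl]oxy}-4H-1,3-benzodioxin-7-yl 4-methylbenzenesulfonate | CC1(C)Oc2cc(OS(=O)(=O)c3ccc(C)cc3)cc(OS(=O)(=O)C(F)(F)F)c2C(=O)O1 | intermediate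
6 | 1-heptyne | CCCCCC#C | starting material
7 | 5-(hept-1-yn-1-yl)-2,2-dimethyl-4-oxo-4H-1,3-benzodioxin-7-yl 4-methylbenzenesulfonate | CCCCCC#Cc1cc(OS(=O)(=O)c2ccc(C)cc2)cc2OC(C)(C)OC(=O)c12 | intermediate
8 | 3-methoxy-5-pentylphenyl 2-(hept-1-yn-1-yl)-6-hydroxy-4-(tosyloxy)benzoate | CCCCCC#Cc1cc(OS(=O)(=O)c2ccc(C)cc2)cc(O)c1C(=O)Oc1cc(OC)cc(CCCCC)c1 | intermediate
9 | 1-(hept-1-yn-1-yl)-8-methoxy-11-oxo-6-pentyl-11H-dibenzo[b,e][1,4]dioxepin-3-yl 4-methylbenzenesulfonate | CCCCCC#Cc1cc(OS(=O)(=O)c2ccc(C)cc2)cc2Oc3c(CCCCC)cc(OC)cc3OC(=O)c12 | intermediate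
10 | 2-(hept-1-yn-1-yl)-6-(2-hydroxy-4-methoxy-6-pentylphenoxy)-4-(tosyloxy)benzoic acid (ring-opened tosyl acid) | CCCCCC#Cc1cc(OS(=O)(=O)c2ccc(C)cc2)cc(Oc2c(O)cc(OC)cc2CCCCC)c1C(=O)O | intermediate
11 | 2-(hept-1-yn-1-yl)-4-hydroxy-6-(2-hydroxy-4-methoxy-6-pentylphenoxy)benzoic acid | CCCCCC#Cc1cc(O)cc(Oc2c(O)cc(OC)cc2CCCCC)c1C(=O)O | intermediate
12 | 6-hydroxy-8-(2-hydroxy-4-methoxy-6-pentylphenoxy)-3-pentyl-1H-isochromen-1-one | CCCCCc1cc2cc(O)cc(Oc3c(O)cc(OC)cc3CCCCC)c2c(=O)o1 | target

**Step count and risks**

Total steps: 8. Longest linear sequence: 7 steps (3 to 12, steps 2–8).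

Steps most likely to fail:

1. Step 6 (proposed new method). The radical cation may couple intermolecularly to biaryl dimers faster than the ester reaches its s-cis geometry, oxygen may attack C3' instead of C1', or the more electron-rich product may be over-oxidized. Fallback, from 8 back to 9, replacing C–H oxidation by halogen-based C–O coupling: electrophilic bromination with NBS in MeCN at 0 °C should go para to the methoxy group of the ester ring, the most activated arene, and give 2-bromo-5-methoxy-3-pentylphenyl 2-(hept-1-yn-1-yl)-6-hydroxy-4-(tosyloxy)benzoate F1. An intramolecular copper-catalysed Ullmann diaryl ether synthesis (CuI, N,N-dimethylglycine, Cs2CO3, dioxane, 90 °C) should then close the dioxepinone ring to 9.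

2. Step 5. Acyl transfer to the weakly nucleophilic phenoxide at a carbonyl flanked by two ortho substituents may be too slow, and sulfonyl transfer from the tosylate to the phenoxide may compete. Fallback, from 7 back to 8, replacing direct acyl transfer by acid activation: sodium allyloxide (allyl alcohol, NaH, THF, 0 °C) should open the dioxinone to allyl 2-(hept-1-yn-1-yl)-6-hydroxy-4-(tosyloxy)benzoate F2. Pd(PPh3)4 with morpholine should remove the allyl group to give 2-(hept-1-yn-1-yl)-6-hydroxy-4-(tosyloxy)benzoic acid F3. Steglich esterification (DCC, cat. DMAP, CH2Cl2) with 2 should then give 8.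

3. Step 8. Closure may go 5-exo to an alkylidene phthalide, or the strong acid may attack the electron-rich phenoxy ring. Fallback, from 9 back to 12, replacing steps 7 and 8 and using the ester carbonyl as the nucleophile: with Ph3PAuNTf2 (5 mol %) in dioxane/H2O at 60 °C the depsidone carbonyl oxygen should add 6-endo to the gold-activated alkyne, the only mode that leads to an aromatic 2-benzopyrylium ion. Water then adds at C1 and the 2'-phenol is expelled, giving 8-(2-hydroxy-4-methoxy-6-pentylphenoxy)-1-oxo-3-pentyl-1H-isochromen-6-yl 4-methylbenzenesulfonate F4. KOH in aqueous dioxane should cleave the sulfonate and reversibly open the lactone to 4-hydroxy-2-(2-hydroxy-4-methoxy-6-pentylphenoxy)-6-(2-oxoheptyl)benzoic acid F5, which should reclose to 12 with loss of water on acidification and warming.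

Further compounds
F1 | step 6 | 2-bromo-5-methoxy-3-pentylphenyl 2-(hept-1-yn-1-yl)-6-hydroxy-4-(tosyloxy)benzoate | CCCCCC#Cc1cc(OS(=O)(=O)c2ccc(C)cc2)cc(O)c1C(=O)Oc1cc(OC)cc(CCCCC)c1Br
F2 | step 5 | allyl 2-(hept-1-yn-1-yl)-6-hydroxy-4-(tosyloxy)benzoate | CCCCCC#Cc1cc(OS(=O)(=O)c2ccc(C)cc2)cc(O)c1C(=O)OCC=C
F3 | step 5 | 2-(hept-1-yn-1-yl)-6-hydroxy-4-(tosyloxy)benzoic acid | CCCCCC#Cc1cc(OS(=O)(=O)c2ccc(C)cc2)cc(O)c1C(=O)O
F4 | step 8 | 8-(2-hydroxy-4-methoxy-6-pentylphenoxy)-1-oxo-3-pentyl-1H-isochromen-6-yl 4-methylbenzenesulfonate | CCCCCc1cc2cc(OS(=O)(=O)c3ccc(C)cc3)cc(Oc3c(O)cc(OC)cc3CCCCC)c2c(=O)o1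
F5 | step 8 | 4-hydroxy-2-(2-hydroxy-4-methoxy-6-pentylphenoxy)-6-(2-oxoheptyl)benzoic acid | CCCCCC(=O)Cc1cc(O)cc(Oc2c(O)cc(OC)cc2CCCCC)c1C(=O)O
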